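**Retrosynthetic overview**
- Kushenol G is reached by taking off three allyl groups, one MOM group and one TES group from a protected flavonol. Ring C (O1–C2 bond, C3–OH) comes from an Algar–Flynn–Oyamada oxidation of a 2'-hydroxychalcone, and the C2–C3 bond from an aldol condensation of a ring A acetophenone with 2,4-bis(allyloxy)benzaldehyde (ring B, bought as the dihydroxy aldehyde).
- The acetophenone carbon C4 is put on C4a by ortho-formylation of a ring A phenol whose only free hydroxyl is O1, followed by methyl addition and oxidation.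
- Ring A is made by benzannulation of 3-(methoxymethoxy)cyclobutenone (C8a, C4a, C5, C6 with O1 and O5) with a siloxyalkyne (C7 with O7, C8 with the side chain). The strategy rests on ring A being a phloroglucinol in which C8 (alkyl), C6 (H) and C4a (acyl) each lie between two oxygen-bearing carbons, so that O1, O5 and O7 must leave the ring-forming step already told apart.
- The siloxyalkyne comes from a Kowalski homologation of an ester cut out of (R)-limonene oxide: limonene C4 is C2'', the opened ring gives C1'' and C3''–C5'', the ester carbon becomes C7 and the carbon from CH2Br2 becomes C8.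
- Ring order: ring B is bought, ring A is built in step 8, ring C is closed last in step 15.

Key step: step 8

Assumption: commercial (+)-limonene 1,2-oxide [(4R), cis/trans mixture at C1/C2] is the chiral starting material; both epoxide diastereomers converge in step 1, and C4 of limonene becomes C2'' of the target without ever being touched.
Abbreviation: SC = (2R)-5-methyl-2-(prop-1-en-2-yl)-5-(triethylsilyloxy)hexyl, the TES-protected side chain. Flavone numbering is used for the target (ring B primed, side chain C1''–C5'').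

**Step 1**
Reactants: 1 (4R)-limonene 1,2-oxide
Product: 3 (3R)-6-oxo-3-(prop-1-en-2-yl)heptanal, via diol 2 (not isolated)
Conditions: H5IO6 (1.1 equiv), THF/H2O, 0 °C → rt
Reagents that add atoms: water, O
Why: Acid-promoted epoxide hydrolysis and Malaprade glycol cleavage run in one flask, both epoxide diastereomers converge on the same seco keto aldehyde, and the isopropenyl group and the ring stereocentre (C3 of 3, later C2'') are not involved.

**Step 2**
Reactants: 3 (3R)-6-oxo-3-(prop-1-en-2-yl)heptanal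
Product: 4 (3R)-6-oxo-3-(prop-1-en-2-yl)heptanoic acid
Conditions: NaClO2, NaH2PO4, 2-methyl-2-butene, t-BuOH/H2O, 0 °C → rt
Reagents that add atoms: sodium chlorite, [Na+].[O-]Cl=O
Why: Pinnick oxidation converts the aldehyde into the acid under buffered conditions in which the methyl ketone is inert, and the scavenger alkene takes up the hypochlorous acid before it can add to the isopropenyl group.

**Step 3**
Reactants: 4 (3R)-6-oxo-3-(prop-1-en-2-yl)heptanoic acid
Product: 5 (3R)-6-hydroxy-6-methyl-3-(prop-1-en-2-yl)heptanoic acid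
Conditions: MeMgBr (2.5 equiv), THF, −20 → 0 °C; then 1 M HCl, 0 °C
Reagents that add atoms: methylmagnesium bromide, C[Mg]Br
Why: Grignard addition in which the first equivalent turns the acid into a magnesium carboxylate that resists further attack, so the second equivalent adds only to the ketone and gives the C5'' carbinol carrying two identical methyl groups (no new stereocentre).

**Step 4**
Reactants: 5 (3R)-6-hydroxy-6-methyl-3-(prop-1-en-2-yl)heptanoic acid
Product: 6 methyl (3R)-6-hydroxy-6-methyl-3-(prop-1-en-2-yl)heptanoate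
Conditions: MeI, K2CO3, DMF, rt
Reagents that add atoms: iodomethane, CI
Why: SN2 O-alkylation of the potassium carboxylate gives the methyl ester, while the hindered tertiary alcohol is not methylated by K2CO3 and MeI.

**Step 5**
Reactants: 6 methyl (3R)-6-hydroxy-6-methyl-3-(prop-1-en-2-yl)heptanoate
Product: 7 methyl (3R)-6-methyl-3-(prop-1-en-2-yl)-6-(triethylsilyloxy)heptanoate
Conditions: TESOTf, 2,6-lutidine, CH2Cl2, −78 → 0 °C
Reagents that add atoms: triethylsilyl trifluoromethanesulfonate, CC[Si](CC)(CC)OS(=O)(=O)C(F)(F)F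
Why: Silylation with a silyl triflate and a hindered pyridine base is the standard way to cap a tertiary alcohol, and the TES ether keeps the hydroxyl away from the organolithium reagents of step 6 and the ketenes of step 8.

**Step 6**
Reactants: 7 methyl (3R)-6-methyl-3-(prop-1-en-2-yl)-6-(triethylsilyloxy)heptanoate
Product: 10 (4R)-7-methyl-4-(prop-1-en-2-yl)-7-(triethylsilyloxy)-1-(triisopropylsilyloxy)oct-1-yne, via lithium dibromoenolate 8 (not isolated), via lithium ynolate 9 (not isolated)
Conditions: CH2Br2, lithium 2,2,6,6-tetramethylpiperidide, THF, −78 °C; then 7; LiN(SiMe3)2; n-BuLi, −78 °C → rt; i-Pr3SiCl, −78 → 0 °C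
Reagents that add atoms: dibromomethane, BrCBr; chlorotriisopropylsilane, CC(C)[Si](Cl)(C(C)C)C(C)C
Why: Kowalski homologation, in which dibromomethyllithium adds to the ester, the derived dibromo enolate 8 undergoes bromine–lithium exchange and 1,2-shift of the alkyl group to ynolate 9, and the bulky chlorosilane traps 9 on oxygen, so the ester carbon becomes the oxygen-bearing alkyne carbon (future C7) and the carbon from CH2Br2 the alkyl-bearing one (future C8).

**Step 7**
Reactants: 11 cyclobutane-1,3-dione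
Product: 12 3-(methoxymethoxy)cyclobut-2-en-1-one
Conditions: MOMCl, i-Pr2NEt, CH2Cl2, 0 °C
Reagents that add atoms: chloromethyl methyl ether, COCCl
Why: The dione is a strongly acidic vinylogous acid whose amine enolate is alkylated on oxygen by the hard electrophile MOMCl (enol ether formation), which gives the vinylogous ester needed as the four-carbon partner.

**Step 8**
Reactants: 10 (4R)-7-methyl-4-(prop-1-en-2-yl)-7-(triethylsilyloxy)-1-(triisopropylsilyloxy)oct-1-yne; 12 3-(methoxymethoxy)cyclobut-2-en-1-one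
Product: 17 2-SC-5-(methoxymethoxy)-3-(triisopropylsilyloxy)phenol, via alkoxyvinylketene 13 (not isolated), via vinylcyclobutenone 14 (not isolated), via dienylketene 15 (not isolated), via cyclohexadienone 16 (not isolated)
Conditions: toluene, 80 °C then 110 °C, sealed tube, argon; 12 (1.2 equiv) added in portions
Reagents that add atoms: none
Why: Heating opens cyclobutenone 12 by four-electron electrocyclic ring opening to alkoxyvinylketene 13, whose ketene carbon is attacked by the nucleophilic alkyl-bearing carbon of siloxyalkyne 10 in a regioselective (2+2) cycloaddition that gives vinylcyclobutenone 14 (bonds C8–C8a and C6–C7). A second four-electron ring opening gives dienylketene 15, and ring A closes by six-electron electrocyclisation (bond C4a–C8a) to cyclohexadienone 16, which tautomerises to phenol 17. The closest known reaction type is the Danheiser benzannulation of cyclobutenones with siloxyalkynes to resorcinol monosilyl ethers; the 3-alkoxy group on the cyclobutenone is the less usual element and may call for the upper end of the temperature range. No stereocentre is formed, and the remote C2'' centre, the isopropenyl group and both silyl ethers are inert under the neutral thermal conditions. The selectivity needed is the orientation of the ketene–alkyne (2+2) step, which the oxygen-induced polarisation of the ynol ether secures, so the side chain ends up between the free hydroxyl (future O1) and the silyloxy group (O7), with the MOM ether at C5.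

**Step 9**
Reactants: 17 2-SC-5-(methoxymethoxy)-3-(triisopropylsilyloxy)phenol
Product: 19 2-hydroxy-6-(methoxymethoxy)-3-SC-4-(triisopropylsilyloxy)benzaldehyde, via salicyl alcohol 18 (not isolated)
Conditions: MgCl2, Et3N, (CH2O)n, THF, reflux; aq NH4Cl work-up
Reagents that add atoms: paraformaldehyde (formaldehyde), C=O
Why: Casnati–Skattebøl ortho-formylation, in which the magnesium phenoxide delivers formaldehyde to the ortho carbon and a second formaldehyde oxidises salicyl alcohol 18 by hydride transfer; C4a is the only free ortho position, the para position C6 is not attacked, and the base-buffered medium spares the MOM and silyl ethers.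

**Step 10**
Reactants: 19 2-hydroxy-6-(methoxymethoxy)-3-SC-4-(triisopropylsilyloxy)benzaldehyde
Product: 21 4-(allyloxy)-2-hydroxy-6-(methoxymethoxy)-3-SC-benzaldehyde, via caesium phenoxide 20 (not isolated)
Conditions: CsF (2 equiv), allyl bromide (1.1 equiv), DMF, 0 °C → rt
Reagents that add atoms: allyl bromide, C=CCBr
Why: Fluoride cleaves the aryl silyl ether much faster than the tertiary alkyl TES ether, and the liberated para-phenoxide 20 is allylated in a Williamson etherification while the O1 hydroxyl, hydrogen-bonded to the aldehyde and flanked by the side chain, stays free; the exchange is made because an aryl silyl ether would not survive the hydroxide of steps 14 and 15.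

**Step 11**
Reactants: 21 4-(allyloxy)-2-hydroxy-6-(methoxymethoxy)-3-SC-benzaldehyde
Product: 22 1-[4-(allyloxy)-2-hydroxy-6-(methoxymethoxy)-3-SC-phenyl]ethan-1-ol
Conditions: MeMgBr (3 equiv), THF, −78 → 0 °C; aq NH4Cl; used crude
Reagents that add atoms: methylmagnesium bromide, C[Mg]Br
Why: Grignard addition to the aldehyde after deprotonation of the phenol gives the secondary benzylic alcohol, whose new carbinol centre is formed without control and is removed in step 12.

**Step 12**
Reactants: 22 1-[4-(allyloxy)-2-hydroxy-6-(methoxymethoxy)-3-SC-phenyl]ethan-1-ol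
Product: 23 1-[4-(allyloxy)-2-hydroxy-6-(methoxymethoxy)-3-SC-phenyl]ethan-1-one
Conditions: MnO2 (activated, excess), CH2Cl2, rt
Reagents that add atoms: none
Why: MnO2 oxidises benzylic alcohols selectively under neutral conditions, which avoids ionisation of the electron-rich ortho-hydroxybenzyl alcohol and leaves the allyl ether, isopropenyl group and phenol alone.

**Step 13**
Reactants: 24 2,4-dihydroxybenzaldehyde
Product: 25 2,4-bis(allyloxy)benzaldehyde
Conditions: allyl bromide (2.5 equiv), K2CO3, DMF, 60 °C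
Reagents that add atoms: allyl bromide, C=CCBr
Why: Twofold Williamson etherification of the commercial dihydroxy aldehyde; allyl groups are chosen because they survive hydroxide and alkaline peroxide and come off at the end under neutral conditions that do not touch the side chain.

**Step 14**
Reactants: 23 1-[4-(allyloxy)-2-hydroxy-6-(methoxymethoxy)-3-SC-phenyl]ethan-1-one; 25 2,4-bis(allyloxy)benzaldehyde
Product: 27 (E)-1-[4-(allyloxy)-2-hydroxy-6-(methoxymethoxy)-3-SC-phenyl]-3-[2,4-bis(allyloxy)phenyl]prop-2-en-1-one, via aldol adduct 26 (not isolated)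
Conditions: KOH, EtOH, rt
Reagents that add atoms: none
Why: Claisen–Schmidt condensation of the methyl ketone enolate with the non-enolisable aldehyde forms the C2–C3 bond, and aldol adduct 26 dehydrates to the (E)-enone under thermodynamic control.

**Step 15**
Reactants: 27 (E)-1-[4-(allyloxy)-2-hydroxy-6-(methoxymethoxy)-3-SC-phenyl]-3-[2,4-bis(allyloxy)phenyl]prop-2-en-1-one
Product: 29 7-(allyloxy)-2-[2,4-bis(allyloxy)phenyl]-3-hydroxy-5-(methoxymethoxy)-8-SC-4H-chromen-4-one, via dihydroflavonol 28 (not isolated)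
Conditions: 30% H2O2, NaOH, MeOH, 0 °C → rt
Reagents that add atoms: hydrogen peroxide, OO
Why: Algar–Flynn–Oyamada reaction, in which alkaline hydrogen peroxide oxidises the enone while the O1 phenoxide closes ring C at the β-carbon (six-membered closure forming O1–C2) and dihydroflavonol 28 is dehydrogenated in the same medium; unactivated alkenes (isopropenyl, allyl) do not react with alkaline peroxide, and the two transient stereocentres of 28 disappear.

**Step 16**
Reactants: 29 7-(allyloxy)-2-[2,4-bis(allyloxy)phenyl]-3-hydroxy-5-(methoxymethoxy)-8-SC-4H-chromen-4-one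
Product: 30 7-(allyloxy)-2-[2,4-bis(allyloxy)phenyl]-3,5-dihydroxy-8-[(2R)-5-hydroxy-5-methyl-2-(prop-1-en-2-yl)hexyl]-4H-chromen-4-one
Conditions: HCl (0.5 M, aq), MeOH/THF, 0 °C → rt
Reagents that add atoms: none
Why: Acid-catalysed solvolysis of the acetal and of the silyl ether, in which the 5-O-MOM group is activated by the peri C4 carbonyl and the tertiary TES ether is labile, so dilute acid at room temperature should suffice without ionising the isopropenyl group or the tertiary alcohol, while the allyl group still on O7 blocks chroman formation with the side chain.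

**Step 17**
Reactants: 30 7-(allyloxy)-2-[2,4-bis(allyloxy)phenyl]-3,5-dihydroxy-8-[(2R)-5-hydroxy-5-methyl-2-(prop-1-en-2-yl)hexyl]-4H-chromen-4-one
Product: 31 Kushenol G
Conditions: Pd(PPh3)4 (10 mol %), morpholine, THF, rt, argon
Reagents that add atoms: none
Why: Tsuji–Trost deallylation, in which zerovalent palladium ionises the three aryl allyl ethers to π-allyl complexes that are intercepted by morpholine, while the isopropenyl group (no allylic leaving group), the tertiary alcohol and the C2'' stereocentre are untouched.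

**Compound list**
1 | (4R)-limonene 1,2-oxide (cis/trans mixture at C1/C2) | C=C(C)[C@@H]1CCC2(C)OC2C1 | starting material
2 | (4R)-p-menth-8-ene-1,2-diol | C=C(C)[C@@H]1CCC(C)(O)C(O)C1 | intermediate
3 | (3R)-6-oxo-3-(prop-1-en-2-yl)heptanal | C=C(C)[C@H](CCC(C)=O)CC=O | intermediate
4 | (3R)-6-oxo-3-(prop-1-en-2-yl)heptanoic acid | C=C(C)[C@H](CCC(C)=O)CC(=O)O | intermediate
5 | (3R)-6-hydroxy-6-methyl-3-(prop-1-en-2-yl)heptanoic acid | C=C(C)[C@H](CCC(C)(C)O)CC(=O)O | intermediate
6 | methyl (3R)-6-hydroxy-6-methyl-3-(prop-1-en-2-yl)heptanoate | C=C(C)[C@H](CCC(C)(C)O)CC(=O)OC | intermediate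
7 | methyl (3R)-6-methyl-3-(prop-1-en-2-yl)-6-(triethylsilyloxy)heptanoate | C=C(C)[C@H](CCC(C)(C)O[Si](CC)(CC)CC)CC(=O)OC | intermediate
8 | lithium enolate of (4R)-1,1-dibromo-7-methyl-4-(prop-1-en-2-yl)-7-(triethylsilyloxy)octan-2-one | C=C(C)[C@H](CCC(C)(C)O[Si](CC)(CC)CC)CC(O[Li])=C(Br)Br | intermediate
9 | lithium (4R)-7-methyl-4-(prop-1-en-2-yl)-7-(triethylsilyloxy)oct-1-yn-1-olate | C=C(C)[C@H](CCC(C)(C)O[Si](CC)(CC)CC)CC#CO[Li] | intermediate
10 | (4R)-7-methyl-4-(prop-1-en-2-yl)-7-(triethylsilyloxy)-1-(triisopropylsilyloxy)oct-1-yne | C=C(C)[C@H](CCC(C)(C)O[Si](CC)(CC)CC)CC#CO[Si](C(C)C)(C(C)C)C(C)C | intermediate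
11 | cyclobutane-1,3-dione | O=C1CC(=O)C1 | starting material
12 | 3-(methoxymethoxy)cyclobut-2-en-1-one | O=C1C=C(OCOC)C1 | intermediate
13 | 3-(methoxymethoxy)buta-1,3-dien-1-one (alkoxyvinylketene) | C=C(OCOC)C=C=O | intermediate
14 | 4-[1-(methoxymethoxy)vinyl]-2-SC-3-(triisopropylsilyloxy)cyclobut-2-en-1-one (both epimers at ring C4) | C=C(C)[C@H](CCC(C)(C)O[Si](CC)(CC)CC)CC1=C(O[Si](C(C)C)(C(C)C)C(C)C)C(C(=C)OCOC)C1=O | intermediate
15 | (3E)-5-(methoxymethoxy)-2-SC-3-(triisopropylsilyloxy)hexa-1,3,5-trien-1-one (ketene and vinyl ends cis across the central C=C) | C=C(C)[C@H](CCC(C)(C)O[Si](CC)(CC)CC)CC(=C=O)/C(O[Si](C(C)C)(C(C)C)C(C)C)=C\C(=C)OCOC | intermediate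
16 | 5-(methoxymethoxy)-2-SC-3-(triisopropylsilyloxy)cyclohexa-2,4-dien-1-one | C=C(C)[C@H](CCC(C)(C)O[Si](CC)(CC)CC)CC1=C(O[Si](C(C)C)(C(C)C)C(C)C)C=C(OCOC)CC1=O | intermediate
17 | 2-SC-5-(methoxymethoxy)-3-(triisopropylsilyloxy)phenol | C=C(C)[C@H](CCC(C)(C)O[Si](CC)(CC)CC)Cc1c(O)cc(OCOC)cc1O[Si](C(C)C)(C(C)C)C(C)C | intermediate
18 | 2-(hydroxymethyl)-3-(methoxymethoxy)-6-SC-5-(triisopropylsilyloxy)phenol | C=C(C)[C@H](CCC(C)(C)O[Si](CC)(CC)CC)Cc1c(O)c(CO)c(OCOC)cc1O[Si](C(C)C)(C(C)C)C(C)C | intermediate
19 | 2-hydroxy-6-(methoxymethoxy)-3-SC-4-(triisopropylsilyloxy)benzaldehyde | C=C(C)[C@H](CCC(C)(C)O[Si](CC)(CC)CC)Cc1c(O)c(C=O)c(OCOC)cc1O[Si](C(C)C)(C(C)C)C(C)C | intermediate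
20 | caesium 4-phenoxide of 2,4-dihydroxy-6-(methoxymethoxy)-3-SC-benzaldehyde | C=C(C)[C@H](CCC(C)(C)O[Si](CC)(CC)CC)Cc1c(O)c(C=O)c(OCOC)cc1[O-].[Cs+] | intermediate
21 | 4-(allyloxy)-2-hydroxy-6-(methoxymethoxy)-3-SC-benzaldehyde | C=C(C)[C@H](CCC(C)(C)O[Si](CC)(CC)CC)Cc1c(O)c(C=O)c(OCOC)cc1OCC=C | intermediate
22 | 1-[4-(allyloxy)-2-hydroxy-6-(methoxymethoxy)-3-SC-phenyl]ethan-1-ol (both carbinol epimers) | C=C(C)[C@H](CCC(C)(C)O[Si](CC)(CC)CC)Cc1c(O)c(C(C)O)c(OCOC)cc1OCC=C | intermediate
23 | 1-[4-(allyloxy)-2-hydroxy-6-(methoxymethoxy)-3-SC-phenyl]ethan-1-one | C=C(C)[C@H](CCC(C)(C)O[Si](CC)(CC)CC)Cc1c(O)c(C(C)=O)c(OCOC)cc1OCC=C | intermediate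
24 | 2,4-dihydroxybenzaldehyde | O=Cc1ccc(O)cc1O | starting material
25 | 2,4-bis(allyloxy)benzaldehyde | O=Cc1ccc(OCC=C)cc1OCC=C | intermediate
26 | 1-[4-(allyloxy)-2-hydroxy-6-(methoxymethoxy)-3-SC-phenyl]-3-[2,4-bis(allyloxy)phenyl]-3-hydroxypropan-1-one (both carbinol epimers) | C=C(C)[C@H](CCC(C)(C)O[Si](CC)(CC)CC)Cc1c(O)c(C(=O)CC(O)c2ccc(OCC=C)cc2OCC=C)c(OCOC)cc1OCC=C | intermediate
27 | (E)-1-[4-(allyloxy)-2-hydroxy-6-(methoxymethoxy)-3-SC-phenyl]-3-[2,4-bis(allyloxy)phenyl]prop-2-en-1-one | C=C(C)[C@H](CCC(C)(C)O[Si](CC)(CC)CC)Cc1c(O)c(C(=O)/C=C/c2ccc(OCC=C)cc2OCC=C)c(OCOC)cc1OCC=C | intermediate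
28 | 7-(allyloxy)-2-[2,4-bis(allyloxy)phenyl]-3-hydroxy-5-(methoxymethoxy)-8-SC-chroman-4-one (C2/C3 isomers) | C=C(C)[C@H](CCC(C)(C)O[Si](CC)(CC)CC)Cc1c(OCC=C)cc(OCOC)c2c1OC(c3ccc(OCC=C)cc3OCC=C)C(O)C2=O | intermediate
29 | 7-(allyloxy)-2-[2,4-bis(allyloxy)phenyl]-3-hydroxy-5-(methoxymethoxy)-8-SC-4H-chromen-4-one | C=C(C)[C@H](CCC(C)(C)O[Si](CC)(CC)CC)Cc1c(OCC=C)cc(OCOC)c2c(=O)c(O)c(-c3ccc(OCC=C)cc3OCC=C)oc12 | intermediate
30 | 7-(allyloxy)-2-[2,4-bis(allyloxy)phenyl]-3,5-dihydroxy-8-[(2R)-5-hydroxy-5-methyl-2-(prop-1-en-2-yl)hexyl]-4H-chromen-4-one | C=C(C)[C@H](CCC(C)(C)O)Cc1c(OCC=C)cc(O)c2c(=O)c(O)c(-c3ccc(OCC=C)cc3OCC=C)oc12 | intermediate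
31 | Kushenol G, 2-(2,4-dihydroxyphenyl)-3,5,7-trihydroxy-8-[(2R)-5-hydroxy-5-methyl-2-(prop-1-en-2-yl)hexyl]-4H-chromen-4-one | C=C(C)[C@H](CCC(C)(C)O)Cc1c(O)cc(O)c2c(=O)c(O)c(-c3ccc(O)cc3O)oc12 | target

**Step count**
Total: 17 steps. Longest linear sequence: 15 steps (steps 1–6, 8–12, 14–17); steps 7 and 13 are one-step side branches.

**Steps most likely to fail**

1. Step 8 (benzannulation). The vinylogous-ester stabilisation of 12 may hold back the first ring opening, so that at the temperature then needed the siloxyalkyne isomerises by silyl shift to a silylketene, or ketene 13 is used up by dimerisation or by acylating the product phenol before it meets the alkyne. The fallback makes the same ketene 13 at or below room temperature by 1,4-dehydrochlorination of a β-alkoxycrotonyl chloride, a known way to vinylketenes. It sets out from 10 and comes back to the route at 14. Methyl acetoacetate is O-alkylated (NaH, MOMCl, THF) to methyl (E)-3-(methoxymethoxy)but-2-enoate F1, which is saponified (LiOH, THF/H2O, buffered work-up) to (E)-3-(methoxymethoxy)but-2-enoic acid F2 and converted with 1-chloro-N,N,2-trimethylprop-1-en-1-amine (CH2Cl2, 0 °C) into (E)-3-(methoxymethoxy)but-2-enoyl chloride F3. Slow addition of Et3N to F3 and 10 in toluene at 0 °C → rt should release 13, which is trapped by the alkyne as 14; warming the same solution to 80–110 °C then takes 14 through 15 and 16 to 17.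

2. Step 15 (Algar–Flynn–Oyamada). With a 6'-alkoxy group on ring A and a 2-alkoxy group on ring B, the phenoxide may close onto the α-carbon (five-membered ring) and give the aurone instead of the flavonol. The fallback closes ring C before C3 is oxidised; it sets out from aldehyde 21 (using 25 for ring B) and comes back at 29. Aldehyde 25 is homologated with dimethyl (1-diazo-2-oxopropyl)phosphonate (K2CO3, MeOH) to 2,4-bis(allyloxy)-1-ethynylbenzene F4. Its lithium acetylide (n-BuLi, THF, −78 °C, 2.5 equiv) adds to 21 to give 1-[4-(allyloxy)-2-hydroxy-6-(methoxymethoxy)-3-SC-phenyl]-3-[2,4-bis(allyloxy)phenyl]prop-2-yn-1-ol F5, which MnO2 oxidises to the corresponding ynone 1-[4-(allyloxy)-2-hydroxy-6-(methoxymethoxy)-3-SC-phenyl]-3-[2,4-bis(allyloxy)phenyl]prop-2-yn-1-one F6. Et2NH in EtOH then closes ring C by conjugate addition and addition–elimination (six-membered closure only) to 7-(allyloxy)-2-[2,4-bis(allyloxy)phenyl]-5-(methoxymethoxy)-8-SC-4H-chromen-4-one F7. C3 of F7 is lithiated with LiN(i-Pr)2 (THF, −78 °C), borylated with B(OMe)3 and oxidised with alkaline H2O2 to flavonol 29.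

3. Step 6 (Kowalski homologation). The bromine–lithium exchange and carbenoid rearrangement may stall, so that work-up returns the homologated ester, or the ynolate may be silylated on carbon to a silylketene. The fallback reaches ynolate 9 by oxidation of a lithium acetylide; it sets out from ester 7 and comes back at 9 and so at 10. i-Bu2AlH (CH2Cl2, −78 °C) reduces 7 to (3R)-6-methyl-3-(prop-1-en-2-yl)-6-(triethylsilyloxy)heptanal F8. Homologation with dimethyl (1-diazo-2-oxopropyl)phosphonate (K2CO3, MeOH) gives (4R)-7-methyl-4-(prop-1-en-2-yl)-7-(triethylsilyloxy)oct-1-yne F9. Deprotonation (n-BuLi, THF, −78 °C) and oxidation of the acetylide with LiOOt-Bu (from t-BuOOH and LiN(SiMe3)2, −78 → 0 °C) should give ynolate 9, which is trapped with i-Pr3SiOTf to give 10.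

**Further compounds**
F1 | step 8 | methyl (E)-3-(methoxymethoxy)but-2-enoate | COCO/C(C)=C/C(=O)OC
F2 | step 8 | (E)-3-(methoxymethoxy)but-2-enoic acid | COCO/C(C)=C/C(=O)O
F3 | step 8 | (E)-3-(methoxymethoxy)but-2-enoyl chloride | COCO/C(C)=C/C(=O)Cl
F4 | step 15 | 2,4-bis(allyloxy)-1-ethynylbenzene | C#Cc1ccc(OCC=C)cc1OCC=C
F5 | step 15 | 1-[4-(allyloxy)-2-hydroxy-6-(methoxymethoxy)-3-SC-phenyl]-3-[2,4-bis(allyloxy)phenyl]prop-2-yn-1-ol | C=C(C)[C@H](CCC(C)(C)O[Si](CC)(CC)CC)Cc1c(O)c(C(O)C#Cc2ccc(OCC=C)cc2OCC=C)c(OCOC)cc1OCC=C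
F6 | step 15 | 1-[4-(allyloxy)-2-hydroxy-6-(methoxymethoxy)-3-SC-phenyl]-3-[2,4-bis(allyloxy)phenyl]prop-2-yn-1-one | C=C(C)[C@H](CCC(C)(C)O[Si](CC)(CC)CC)Cc1c(O)c(C(=O)C#Cc2ccc(OCC=C)cc2OCC=C)c(OCOC)cc1OCC=C
F7 | step 15 | 7-(allyloxy)-2-[2,4-bis(allyloxy)phenyl]-5-(methoxymethoxy)-8-SC-4H-chromen-4-one | C=C(C)[C@H](CCC(C)(C)O[Si](CC)(CC)CC)Cc1c(OCC=C)cc(OCOC)c2c(=O)cc(-c3ccc(OCC=C)cc3OCC=C)oc12
F8 | step 6 | (3R)-6-methyl-3-(prop-1-en-2-yl)-6-(triethylsilyloxy)heptanal | C=C(C)[C@H](CCC(C)(C)O[Si](CC)(CC)CC)CC=O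
F9 | step 6 | (4R)-7-methyl-4-(prop-1-en-2-yl)-7-(triethylsilyloxy)oct-1-yne | C=C(C)[C@H](CCC(C)(C)O[Si](CC)(CC)CC)CC#C
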